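**Plan**

1. The retrosynthesis first removes the silyl group from O4', the methyl group from O3 together with the C3–O bond (back to a C3–H flavone), and the prenyl group from O7.
2. Ring C is then cut at C4a–C4, C4–C3 and O1–C2. Its C4 carbonyl lies between C4a of ring A and the C3=C2 unit that carries ring B, with O1 on C8a ortho to C4a; this is the pattern left by an o-iodophenol, CO and an arylacetylene.
3. Forward, ring A enters as 4-iodo-2,5-dimethoxybenzene-1,3-diol (three steps from 2,6-dibromo-4-methoxyphenol; iodination of the symmetric diol is unambiguous). Ring B enters as the TIPS-protected ethynylguaiacol (two steps from vanillin).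
4. The three-component carbonylative annulation closes ring C. Only the hydroxyl ortho to the new acyl group can cyclise, so the other emerges as the free 7-OH and is prenylated.
5. C3 is then oxygenated by lithiation–borylation–oxidation and O-methylated, and the silyl ether is cleaved last.
6. No stereochemistry has to be set: the target has no stereocentre, and its only non-aromatic C=C bond (prenyl) carries two identical methyl groups.

Key step: step 6

Remark: the target is achiral, so "single enantiomer" means the one compound drawn; 2,6-dibromo-4-methoxyphenol is assumed to be a catalogue compound.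

**Route**

Step 1
Reactants: 1 2,6-dibromo-4-methoxyphenol
Product: 2 1,3-dibromo-2,5-dimethoxybenzene
Conditions: MeI, K2CO3, DMF, rt
Reagents that add atoms: iodomethane, CI
Why: Williamson O-methylation; the acidic 2,6-dibromophenol is fully ionised by carbonate and the small electrophile reaches the flanked phenoxide.

Step 2
Reactants: 2 1,3-dibromo-2,5-dimethoxybenzene
Product: 4 2,5-dimethoxybenzene-1,3-diol, via 3-bromo-2,5-dimethoxyphenol 3 (not isolated)
Conditions: Pd2(dba)3 (2 mol %), tBuXPhos (8 mol %), KOH, 1,4-dioxane/H2O (1:1), 100 °C; then aq. HCl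
Reagents that add atoms: potassium hydroxide, [K+].[OH-]
Why: Palladium-catalysed hydroxylation of aryl bromides with hydroxide (Buchwald-type C–O coupling); the bulky biarylphosphine favours C–O reductive elimination over diaryl ether formation, and each C–Br bond has only one ortho substituent.

Step 3
Reactants: 4 2,5-dimethoxybenzene-1,3-diol
Product: 5 4-iodo-2,5-dimethoxybenzene-1,3-diol
Conditions: NIS (1.0 equiv), MeCN, −20 → 0 °C, dark
Reagents that add atoms: N-iodosuccinimide, O=C1CCC(=O)N1I
Why: Electrophilic aromatic iodination; C4 and C6 are the only free positions and are equivalent by symmetry, so one equivalent of NIS at low temperature should give a single mono-iodide.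

Step 4
Reactants: 6 vanillin
Product: 7 3-methoxy-4-(triisopropylsilyloxy)benzaldehyde
Conditions: TIPSCl, imidazole, DMF, rt
Reagents that add atoms: chlorotriisopropylsilane, CC(C)[Si](Cl)(C(C)C)C(C)C
Why: Imidazole-mediated silylation of the phenol; the bulky TIPS ether is chosen to survive amine, amide base and carbonate and to leave with fluoride at the end.

Step 5
Reactants: 7 3-methoxy-4-(triisopropylsilyloxy)benzaldehyde
Product: 8 (4-ethynyl-2-methoxyphenoxy)triisopropylsilane
Conditions: TMSCHN2, LDA, THF, −78 °C → rt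
Reagents that add atoms: (trimethylsilyl)diazomethane, C[Si](C)(C)C=[N+]=[N-]
Why: Colvin rearrangement (aprotic Seyferth–Gilbert-type homologation): lithiated TMS-diazomethane adds to the aldehyde, silanolate leaves in a Peterson-type elimination, and nitrogen loss with a 1,2-hydrogen shift gives the terminal alkyne without the carbonate/methanol that would endanger the aryl silyl ether.

Step 6
Reactants: 5 4-iodo-2,5-dimethoxybenzene-1,3-diol; 8 (4-ethynyl-2-methoxyphenoxy)triisopropylsilane; 9 carbon monoxide
Product: 12 7-hydroxy-5,8-dimethoxy-2-[3-methoxy-4-(triisopropylsilyloxy)phenyl]-4H-chromen-4-one, via ynone 10 (not isolated), via enaminone 11 (not isolated)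
Conditions: PdCl2(dppf) (5 mol %), CO (10 bar), Et2NH, 90 °C
Reagents that add atoms: none
Why: Pd(0) inserts into the C–I bond of 5 (the future C4a), CO insertion gives the aroyl–palladium species that carries C4, and amine-assisted alkynyl transfer from 8 followed by reductive elimination forms C4–C3 of ynone 10. Diethylamine then adds to the ynone to give enaminone 11, and the hydroxyl ortho to the acyl group displaces the amine at the β-carbon in a 6-endo addition–elimination that forms O1–C2 and closes ring C. The closest known reaction type is the palladium-catalysed carbonylative Sonogashira annulation of 2-iodophenols with terminal arylacetylenes in a secondary amine. No stereocentre is formed. The step needs 6-endo rather than 5-exo closure (flavone, not aurone), which the enaminone pathway secures by making C2 the electrophilic carbon, and it needs CO insertion ahead of direct alkynylation, which copper-free conditions under CO pressure secure. It also needs the correct hydroxyl to close, which the substrate secures because only the C3 hydroxyl of 5 is ortho to the acyl group, so the para hydroxyl is left as the free 7-OH.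

Step 7
Reactants: 12 7-hydroxy-5,8-dimethoxy-2-[3-methoxy-4-(triisopropylsilyloxy)phenyl]-4H-chromen-4-one
Product: 13 5,8-dimethoxy-2-[3-methoxy-4-(triisopropylsilyloxy)phenyl]-7-(3-methylbut-2-en-1-yloxy)-4H-chromen-4-one
Conditions: prenol, PPh3, DIAD, THF, 0 °C → rt
Reagents that add atoms: 3-methylbut-2-en-1-ol, CC(C)=CCO
Why: Mitsunobu etherification; the acidic 7-OH (the only free hydroxyl) is alkylated by the activated primary allylic alcohol in an SN2 sense under neutral conditions that spare the aryl silyl ether.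

Step 8
Reactants: 13 5,8-dimethoxy-2-[3-methoxy-4-(triisopropylsilyloxy)phenyl]-7-(3-methylbut-2-en-1-yloxy)-4H-chromen-4-one
Product: 16 3-hydroxy-5,8-dimethoxy-2-[3-methoxy-4-(triisopropylsilyloxy)phenyl]-7-(3-methylbut-2-en-1-yloxy)-4H-chromen-4-one, via 3-lithioflavone 14 (not isolated), via 3-boronate 15 (not isolated)
Conditions: LDA, THF, −78 °C; B(OMe)3, −78 → 0 °C; then 30% H2O2, aq. NaHCO3, 0 °C
Reagents that add atoms: hydrogen peroxide, OO
Why: Vinylic deprotonation of the flavone at C3 (the most acidic C–H, next to C4=O) with LDA, trapping with trimethyl borate and peroxide oxidation of the C–B bond by 1,2-migration to oxygen; neither the amide base at −78 °C nor weakly basic peroxide touches the prenyl double bond or the TIPS ether.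

Step 9
Reactants: 16 3-hydroxy-5,8-dimethoxy-2-[3-methoxy-4-(triisopropylsilyloxy)phenyl]-7-(3-methylbut-2-en-1-yloxy)-4H-chromen-4-one
Product: 17 3,5,8-trimethoxy-2-[3-methoxy-4-(triisopropylsilyloxy)phenyl]-7-(3-methylbut-2-en-1-yloxy)-4H-chromen-4-one
Conditions: MeI, K2CO3, acetone, 40 °C
Reagents that add atoms: iodomethane, CI
Why: Williamson methylation of the enolic 3-OH, the only acidic proton in the molecule; anhydrous carbonate in acetone should leave the hindered aryl TIPS ether intact.

Step 10
Reactants: 17 3,5,8-trimethoxy-2-[3-methoxy-4-(triisopropylsilyloxy)phenyl]-7-(3-methylbut-2-en-1-yloxy)-4H-chromen-4-one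
Product: 18 2-(4-hydroxy-3-methoxyphenyl)-3,5,8-trimethoxy-7-(3-methylbut-2-en-1-yloxy)-4H-chromen-4-one (4'-hydroxy-3,5,8,3'-tetramethoxy-7-prenyloxyflavone)
Conditions: TBAF, AcOH, THF, 0 °C
Reagents that add atoms: none
Why: Fluoride-induced cleavage of the aryl Si–O bond, driven by Si–F bond formation; acetic acid buffers the liberated phenoxide, and the prenyl ether, methyl ethers and pyranone are inert.

**Compound list**

1 | 2,6-dibromo-4-methoxyphenol | COc1cc(Br)c(O)c(Br)c1 | starting material
2 | 1,3-dibromo-2,5-dimethoxybenzene | COc1cc(Br)c(OC)c(Br)c1 | intermediate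
3 | 3-bromo-2,5-dimethoxyphenol | COc1cc(O)c(OC)c(Br)c1 | intermediate (not isolated)
4 | 2,5-dimethoxybenzene-1,3-diol | COc1cc(O)c(OC)c(O)c1 | intermediate
5 | 4-iodo-2,5-dimethoxybenzene-1,3-diol | COc1cc(O)c(OC)c(O)c1I | intermediate
6 | vanillin (4-hydroxy-3-methoxybenzaldehyde) | COc1cc(C=O)ccc1O | starting material
7 | 3-methoxy-4-(triisopropylsilyloxy)benzaldehyde | COc1cc(C=O)ccc1O[Si](C(C)C)(C(C)C)C(C)C | intermediate
8 | (4-ethynyl-2-methoxyphenoxy)triisopropylsilane | C#Cc1ccc(O[Si](C(C)C)(C(C)C)C(C)C)c(OC)c1 | intermediate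
9 | carbon monoxide | [C-]#[O+] | starting material
10 | 1-(2,4-dihydroxy-3,6-dimethoxyphenyl)-3-[3-methoxy-4-(triisopropylsilyloxy)phenyl]prop-2-yn-1-one | COc1cc(C#CC(=O)c2c(O)c(OC)c(O)cc2OC)ccc1O[Si](C(C)C)(C(C)C)C(C)C | intermediate (not isolated)
11 | 3-(diethylamino)-1-(2,4-dihydroxy-3,6-dimethoxyphenyl)-3-[3-methoxy-4-(triisopropylsilyloxy)phenyl]prop-2-en-1-one (double-bond geometry not defined) | CCN(CC)C(=CC(=O)c1c(O)c(OC)c(O)cc1OC)c1ccc(O[Si](C(C)C)(C(C)C)C(C)C)c(OC)c1 | intermediate (not isolated)
12 | 7-hydroxy-5,8-dimethoxy-2-[3-methoxy-4-(triisopropylsilyloxy)phenyl]-4H-chromen-4-one | COc1cc(-c2cc(=O)c3c(OC)cc(O)c(OC)c3o2)ccc1O[Si](C(C)C)(C(C)C)C(C)C | intermediate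
13 | 5,8-dimethoxy-2-[3-methoxy-4-(triisopropylsilyloxy)phenyl]-7-(3-methylbut-2-en-1-yloxy)-4H-chromen-4-one | COc1cc(-c2cc(=O)c3c(OC)cc(OCC=C(C)C)c(OC)c3o2)ccc1O[Si](C(C)C)(C(C)C)C(C)C | intermediate
14 | 3-lithio derivative of 13 | [Li]c1c(-c2ccc(O[Si](C(C)C)(C(C)C)C(C)C)c(OC)c2)oc2c(OC)c(OCC=C(C)C)cc(OC)c2c1=O | intermediate (not isolated)
15 | 3-(dimethoxyboryl) derivative of 13 | COB(OC)c1c(-c2ccc(O[Si](C(C)C)(C(C)C)C(C)C)c(OC)c2)oc2c(OC)c(OCC=C(C)C)cc(OC)c2c1=O | intermediate (not isolated)
16 | 3-hydroxy-5,8-dimethoxy-2-[3-methoxy-4-(triisopropylsilyloxy)phenyl]-7-(3-methylbut-2-en-1-yloxy)-4H-chromen-4-one | COc1cc(-c2oc3c(OC)c(OCC=C(C)C)cc(OC)c3c(=O)c2O)ccc1O[Si](C(C)C)(C(C)C)C(C)C | intermediate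
17 | 3,5,8-trimethoxy-2-[3-methoxy-4-(triisopropylsilyloxy)phenyl]-7-(3-methylbut-2-en-1-yloxy)-4H-chromen-4-one | COc1cc(-c2oc3c(OC)c(OCC=C(C)C)cc(OC)c3c(=O)c2OC)ccc1O[Si](C(C)C)(C(C)C)C(C)C | intermediate
18 | 4'-hydroxy-3,5,8,3'-tetramethoxy-7-prenyloxyflavone | COc1cc(-c2oc3c(OC)c(OCC=C(C)C)cc(OC)c3c(=O)c2OC)ccc1O | target

**Step count and risks**

Total step count: 10. Longest linear sequence: 8 steps (steps 1, 2, 3, 6, 7, 8, 9, 10).

Steps most likely to fail:

Step 6. The aroyl–palladium intermediate may be captured by diethylamine or by the remote phenoxide before the alkyne is transferred, and the very electron-rich free diol may lose iodine reductively or react sluggishly in oxidative addition. The fallback runs the sequence stepwise on ester-masked phenols. It sets out from 5, which is acetylated (Ac2O, pyridine) to 4-iodo-2,5-dimethoxy-1,3-phenylene diacetate F1. Copper-free carbonylative Sonogashira coupling of this less electron-rich iodide with 8 under CO (1 atm) with PdCl2(PPh3)2 and triethylamine at 25–40 °C, with no secondary amine present, should stop at the isolable ynone 2,5-dimethoxy-4-{3-[3-methoxy-4-(triisopropylsilyloxy)phenyl]prop-2-ynoyl}-1,3-phenylene diacetate F2. A separate treatment with diethylamine in THF then cleaves both acetates and cyclises through the enaminone, returning to the route at 12.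

Step 8. The 3-lithio species may open by β-elimination of the ring phenoxide if it warms before borylation, deprotonation may compete at the allylic O–CH2 of the prenyl ether, and the flavonol may be degraded by peroxide. The fallback hydroxylates C3 by epoxidation before the prenyl group is present. It sets out from 12, which is benzylated (BnOH, PPh3, DIAD) to 7-benzyloxy-5,8-dimethoxy-2-[3-methoxy-4-(triisopropylsilyloxy)phenyl]-4H-chromen-4-one F3. Dimethyldioxirane in acetone should give the racemic 2,3-epoxide of that flavone F4, which catalytic TsOH opens to 7-benzyloxy-3-hydroxy-5,8-dimethoxy-2-[3-methoxy-4-(triisopropylsilyloxy)phenyl]-4H-chromen-4-one F5. Methylation (MeI, K2CO3, acetone) gives 7-benzyloxy-3,5,8-trimethoxy-2-[3-methoxy-4-(triisopropylsilyloxy)phenyl]-4H-chromen-4-one F6, and hydrogenolysis (H2, Pd/C, EtOAc) gives 7-hydroxy-3,5,8-trimethoxy-2-[3-methoxy-4-(triisopropylsilyloxy)phenyl]-4H-chromen-4-one F7. Mitsunobu prenylation as in step 7 comes back to the route at 17.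

Step 2. The second C–O coupling may stall because the intermediate bromophenoxide is a poor partner for oxidative addition, and diaryl ether formation may compete. The fallback replaces direct C–O coupling by C–B coupling and oxidation. It sets out from 2, which undergoes double Miyaura borylation (B2pin2, PdCl2(dppf), KOAc, dioxane, 90 °C) to 2,2'-(2,5-dimethoxy-1,3-phenylene)bis(4,4,5,5-tetramethyl-1,3,2-dioxaborolane) F8. Oxidation with H2O2/NaOH in THF at 0 °C comes back to the route at 4.

**Further compounds**

F1 | step 6 | 4-iodo-2,5-dimethoxy-1,3-phenylene diacetate | CC(=O)Oc1cc(OC)c(I)c(OC(C)=O)c1OC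
F2 | step 6 | 2,5-dimethoxy-4-{3-[3-methoxy-4-(triisopropylsilyloxy)phenyl]prop-2-ynoyl}-1,3-phenylene diacetate | COc1cc(C#CC(=O)c2c(OC)cc(OC(C)=O)c(OC)c2OC(C)=O)ccc1O[Si](C(C)C)(C(C)C)C(C)C
F3 | step 8 | 7-benzyloxy-5,8-dimethoxy-2-[3-methoxy-4-(triisopropylsilyloxy)phenyl]-4H-chromen-4-one | COc1cc(-c2cc(=O)c3c(OC)cc(OCc4ccccc4)c(OC)c3o2)ccc1O[Si](C(C)C)(C(C)C)C(C)C
F4 | step 8 | 7-benzyloxy-2,3-epoxy-5,8-dimethoxy-2-[3-methoxy-4-(triisopropylsilyloxy)phenyl]chroman-4-one (racemic, cis-fused; one enantiomer drawn) | COc1cc([C@]23O[C@H]2C(=O)c2c(OC)cc(OCc4ccccc4)c(OC)c2O3)ccc1O[Si](C(C)C)(C(C)C)C(C)C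
F5 | step 8 | 7-benzyloxy-3-hydroxy-5,8-dimethoxy-2-[3-methoxy-4-(triisopropylsilyloxy)phenyl]-4H-chromen-4-one | COc1cc(-c2oc3c(OC)c(OCc4ccccc4)cc(OC)c3c(=O)c2O)ccc1O[Si](C(C)C)(C(C)C)C(C)C
F6 | step 8 | 7-benzyloxy-3,5,8-trimethoxy-2-[3-methoxy-4-(triisopropylsilyloxy)phenyl]-4H-chromen-4-one | COc1cc(-c2oc3c(OC)c(OCc4ccccc4)cc(OC)c3c(=O)c2OC)ccc1O[Si](C(C)C)(C(C)C)C(C)C
F7 | step 8 | 7-hydroxy-3,5,8-trimethoxy-2-[3-methoxy-4-(triisopropylsilyloxy)phenyl]-4H-chromen-4-one | COc1cc(-c2oc3c(OC)c(O)cc(OC)c3c(=O)c2OC)ccc1O[Si](C(C)C)(C(C)C)C(C)C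
F8 | step 2 | 2,2'-(2,5-dimethoxy-1,3-phenylene)bis(4,4,5,5-tetramethyl-1,3,2-dioxaborolane) | COc1cc(B2OC(C)(C)C(C)(C)O2)c(OC)c(B2OC(C)(C)C(C)(C)O2)c1
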